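The constants come from no measurement; no experiment stands behind them.

If the resting dimer stays at balance with free catalyst and both intermediates turn over in steady state, the catalyst in this flask can be divided up by ratios and one quadratic, without following the time course.

substrate 21 mM; partner 21.0 mM; free catalyst 2.1 mM

    catalyst intermediate B → free catalyst + product (k1 = 0.056 s⁻¹)
    substrate + free catalyst ⇌ catalyst intermediate A (K2 = 94 L mol⁻¹, k2 = 0.29 L mol⁻¹ s⁻¹)
    partner + catalyst intermediate A ⇌ catalyst intermediate B (K3 = 15 L mol⁻¹, k3 = 0.44 L mol⁻¹ s⁻¹)
    2 free catalyst ⇌ resting dimer, settled at all times (K4 = 480 L mol⁻¹)

- a step written with two of one species runs at k times the square of its concentration and takes two of it each time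
- a form made of two catalysts counts as two
- what is bound to the catalyst counts as converted
- charge of substrate (flask): 21 mM

- the form that holds most of the catalyst when 30% of the substrate are converted (resting dimer / free catalyst / catalyst intermediate B / catalyst intermediate A)
- its share of the catalyst then
- factor on the rate of making product when 30% of the substrate are converted if partner is charged twice over
- factor on the rate when 30% of the substrate are converted if free catalyst is charged at 20 mM instead

At 30% conversion [substrate] is 14.7 mM, and [partner] is about 14.7 mM with the difference made by catalyst intermediate A ignored. Each reagent then feeds its step as a pseudo-first-order inflow. Catalyst intermediate B fills from catalyst intermediate A and leaves backward or onward, so this reckoning gives [B]/[A] = 0.0758. Catalyst intermediate A fills from free catalyst and leaves backward or, net, through B, so [A]/[free catalyst] = 0.582. The sum 1.63 is the round factor, the catalyst in the working round per free catalyst. The catalyst balance is then round factor × [free catalyst] + 2·K4·[free catalyst]² = charge, and the rate is k1 × [B].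

The reckoning fills one row per flask with round factor, [free catalyst] and rate:

- as charged: 1.63, 0.858 mM, 7.62 mM h⁻¹
- partner doubled (B per A 0.184, A per free 0.318): 1.38, 0.927 mM, 10.9 mM h⁻¹
- catalyst at 20 mM, round factor kept: 1.63, 3.80 mM, 33.7 mM h⁻¹

The first row puts 40.8% of the catalyst in the free form and 33.6% in the dimer, so free catalyst holds more than the dimer or catalyst intermediate A and is the resting state. In the second row [partner] stands 2.43 times higher, yet the rate gains a factor of 1.43, because A per free catalyst falls. In the last row the charge rises 9.52 times and the rate 4.42 times, because the dimer, at 69.1%, now holds more than the round.

The forecast names free catalyst at 41%, with factors 1.4 and 4.3. It calls the last “a figure I got from a rough time-course estimate rather than steady state”. For that factor the reckoning above gave 4.42, where the forecast gives 4.3.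

The simulation gives free catalyst at 40.9%, with factors 1.42 for doubled partner and 4.69 for 20 mM catalyst. At 0.624 h the resting dimer of the charged flask holds 33.7% and product forms at 7.81 mM h⁻¹. At a conversion of 0.7 in the charged flask, B per A becomes 0.0325, A per free catalyst 0.373, and the round factor 1.38. That gives [free catalyst] 0.924 mM and a rate 0.296 of that at 30%. The flask reads 0.30 at 2.55 h.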